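The synthesis hinges on the C10–C11 bond (longipinane numbering), which is shared by the cyclobutane and by the cyclohexenone ring C10–C11–C1–C2–C3–C4. The C1 ketone and the C9 oxygen are 1,4-related across this bond, so it is formed by intramolecular oxidative coupling of two ketone enolates. In one operation this closes both small rings, creates quaternary C10 and sets C10 and C11. The precursor is a cis-fused bicyclo[5.4.0]undecadienedione with two enones and no cyclobutane. It is built by an organocatalytic Michael/aldol cyclohexenone synthesis, an Ireland–Claisen rearrangement and ring-closing metathesis. Conjugate borylation and an Evans–Tishchenko reduction then install the two different esters.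

Key step: step 11

Remark on numbering: C1 ketone, C2=C3(CH3), C4, C5, C6(CH3)2, C7 (O-senecioyl), C8, C9 (O-isovaleryl), C10(CH3), C11. These numbers are used for all intermediates. Ring A = C10–C11–C1–C2–C3–C4. Ring B = C5–C11–C1–C2–C3–C4. Ring C = cyclobutane C4–C5–C11–C10. Ring D = C4–C5–C6–C7–C8–C9–C10.

Remark on C10: from 11 to 17 the side-chain carbon C10 is carried as a mixture of epimers and drawn without configuration, because it becomes planar in step 11.

Step 1
Reactants: 1 methyl 3,3-dimethylpent-4-enoate
Product: 2 3,3-dimethylpent-4-enal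
Conditions: DIBAL-H (1.05 equiv), CH2Cl2, −78 °C; aq. Rochelle salt
Reagents that add atoms: none
Why: Partial ester reduction with DIBAL-H stops at the aluminium hemiacetal at low temperature and releases the aldehyde only on work-up, and no stereocentre is involved.

Step 2
Reactants: 2 3,3-dimethylpent-4-enal; 3 pent-1-en-3-one
Product: 4 (2S)-2-(2-methylbut-3-en-2-yl)-5-oxoheptanal
Conditions: (S)-2-[methoxy(diphenyl)methyl]pyrrolidine (5 mol %), ethyl 3,4-dihydroxybenzoate (20 mol %), neat, 4 °C
Reagents that add atoms: none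
Why: In this enamine-catalysed asymmetric Michael addition of an aldehyde to a vinyl ketone, the diphenyl(methoxy)methyl group shields one face of the E-enamine, so the C5–C11 bond forms on the open face and C5 is set as S.

Step 3
Reactants: 4 (2S)-2-(2-methylbut-3-en-2-yl)-5-oxoheptanal
Product: 5 (4R)-2-methyl-4-(2-methylbut-3-en-2-yl)cyclohex-2-en-1-one
Conditions: LiOH (cat.), i-PrOH, rt
Reagents that add atoms: none
Why: In this intramolecular aldol condensation (the second half of a Robinson-type annulation) only attack of the ethyl CH2 (C3) on the aldehyde (C4) gives a six-membered ring (ring B), and the mild base should leave C5 intact.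

Step 4
Reactants: 5 (4R)-2-methyl-4-(2-methylbut-3-en-2-yl)cyclohex-2-en-1-one
Product: 6 (1R,4R)-2-methyl-4-(2-methylbut-3-en-2-yl)cyclohex-2-en-1-ol (1,4-trans)
Conditions: NaBH4, CeCl3·7H2O, MeOH, −78 to 0 °C
Reagents that add atoms: none
Why: The Luche reduction gives clean 1,2-reduction, and axial hydride attack on the half-chair with the tert-alkyl group pseudo-equatorial places the C2 hydroxyl pseudo-equatorial, which is trans to the C5 substituent.

Step 5
Reactants: 6 (1R,4R)-2-methyl-4-(2-methylbut-3-en-2-yl)cyclohex-2-en-1-ol; 7 propanoic acid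
Product: 8 (1S,4R)-2-methyl-4-(2-methylbut-3-en-2-yl)cyclohex-2-en-1-yl propanoate (1,4-cis)
Conditions: PPh3, DIAD, toluene, 0 °C to rt
Reagents that add atoms: none
Why: The Mitsunobu esterification inverts C2 by SN2 displacement of the oxyphosphonium group, which puts the C2–O bond on the same ring face as the C5 substituent, and SN2' attack at C4 is blocked by the neighbouring tert-alkyl group.

Step 6
Reactants: 8 (1S,4R)-2-methyl-4-(2-methylbut-3-en-2-yl)cyclohex-2-en-1-yl propanoate
Product: 11 2-[(1S,6R)-2-methyl-6-(2-methylbut-3-en-2-yl)cyclohex-2-en-1-yl]propanoic acid, via silyl ketene acetal 9 (not isolated), via trimethylsilyl ester 10 (not isolated)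
Conditions: LDA, THF, −78 °C; TMSCl; −78 to 60 °C; then 1 M HCl
Reagents that add atoms: none
Why: The Ireland–Claisen rearrangement is suprafacial, so the C4–C10 bond forms on the face that carried the C2–O bond (pseudo-axial O, pseudo-equatorial C5 group), which makes C10 cis to C6 and moves the double bond to C2=C3.

Step 7
Reactants: 11 2-[(1S,6R)-2-methyl-6-(2-methylbut-3-en-2-yl)cyclohex-2-en-1-yl]propanoic acid
Product: 13 N-methoxy-N-methyl amide of 11, via acyl imidazolide 12 (not isolated)
Conditions: 1,1'-carbonyldiimidazole, CH2Cl2, rt; then MeNHOMe, rt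
Reagents that add atoms: N,O-dimethylhydroxylamine CNOC
Why: Weinreb amide formation through the acyl imidazolide is a neutral acyl transfer that touches neither alkene nor C4 and C5.

Step 8
Reactants: 13 N-methoxy-N-methyl amide of 11; 14 vinylmagnesium bromide
Product: 15 4-[(1S,6R)-2-methyl-6-(2-methylbut-3-en-2-yl)cyclohex-2-en-1-yl]pent-1-en-3-one
Conditions: THF, 0 °C; cold aq. NH4Cl
Reagents that add atoms: none
Why: In this Weinreb ketone synthesis the chelated tetrahedral magnesium adduct survives until the quench, so a single vinyl group (C8 plus a terminal CH2) is added and the C9 vinyl ketone results.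

Step 9
Reactants: 15 4-[(1S,6R)-2-methyl-6-(2-methylbut-3-en-2-yl)cyclohex-2-en-1-yl]pent-1-en-3-one
Product: 16 (4S,5R)-3,6,6,10-tetramethylbicyclo[5.4.0]undeca-2,7-dien-9-one (route numbering; cis-fused)
Conditions: second-generation Hoveyda–Grubbs catalyst (10 mol %), toluene, 80 °C, 2 mM, argon sparge
Reagents that add atoms: none
Why: Ring-closing metathesis joins the two terminal alkenes, which are held gauche by the cis C4/C5 arrangement, to the seven-membered Z-enone (ring D), while the trisubstituted C2=C3 bond stays inert.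

Step 10
Reactants: 16 (4S,5R)-3,6,6,10-tetramethylbicyclo[5.4.0]undeca-2,7-dien-9-one
Product: 17 (4S,5R)-3,6,6,10-tetramethylbicyclo[5.4.0]undeca-2,7-diene-1,9-dione (route numbering; cis-fused)
Conditions: CrO3, 3,5-dimethylpyrazole, CH2Cl2, −20 °C
Reagents that add atoms: chromium trioxide O=[Cr](=O)=O
Why: This allylic oxidation of a 1-methylcyclohexene attacks the secondary allylic CH2 next to the unsubstituted alkene carbon (C1) and gives the 3-methylcyclohexenone, the same selectivity that turns alpha-pinene into verbenone.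

Step 11
Reactants: 17 (4S,5R)-3,6,6,10-tetramethylbicyclo[5.4.0]undeca-2,7-diene-1,9-dione
Product: 19 (4R,5S,10R,11R)-longipina-2,7-diene-1,9-dione, via dilithium bis-enolate 18 (not isolated)
Conditions: LDA (2.4 equiv), THF, −78 °C; then Fe(acac)3 (2.2 equiv), THF, −78 to 0 °C, 5 mM
Reagents that add atoms: none
Why: LDA gives the bis-enolate 18, because the ring B enone is deprotonated kinetically at its alpha' carbon C11 and the ring D enone can lose only the C10 proton (C8 is sp2, C6 is quaternary). Trivalent iron takes one electron from the electron-rich tetrasubstituted C9=C10 enolate, the tertiary alpha-keto radical at C10 adds to C11 of the neighbouring dienolate, and a second electron transfer from the resulting radical anion makes the bond formation irreversible; the closest known reaction type is the intramolecular oxidative coupling of ketone bis-enolates to 1,4-diketones, which is known to build strained small rings. The new C10–C11 bond closes ring C in a 4-exo-trig mode with respect to the C11=C1 enolate bond and, through the same bond, ring A in a 6-endo-trig mode. C10 and C11 are controlled by the cis C4–C5 fusion: in the favoured conformer C6 is equatorial on ring B, C10 is axial on ring B and C11 is axial on ring D, so the two enolate carbons face each other at gauche distance and can join on one face only. The step needs ring closure to win over dimerisation and over dehydrogenation of ring B, which is secured by the proximity of the two carbons, by high dilution and by a halide-free oxidant.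

Step 12
Reactants: 19 (4R,5S,10R,11R)-longipina-2,7-diene-1,9-dione
Product: 21 (4R,5S,7R,10R,11R)-7-hydroxylongipin-2-ene-1,9-dione, via C7 pinacol boronate 20 (not isolated)
Conditions: B2pin2, CuCl (5 mol %), NaOt-Bu (10 mol %), (R)-1-[(S)-2-(diphenylphosphino)ferrocenyl]ethyldicyclohexylphosphine (6 mol %), MeOH (2 equiv), THF, rt; then NaBO3·4H2O, THF/H2O, rt
Reagents that add atoms: sodium perborate [Na+].[O-]OB=O
Why: The copper-catalysed asymmetric conjugate borylation picks the beta-monosubstituted C7=C8 enone over the beta,beta-disubstituted C2=C3 enone, the chiral ligand sets C7 because the two enone faces differ only in the remote C1=O and C3–CH3 groups, and the oxidation of the C–B bond proceeds with retention.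

Step 13
Reactants: 21 (4R,5S,7R,10R,11R)-7-hydroxylongipin-2-ene-1,9-dione; 22 3-methylbut-2-enal
Product: 24 (4R,5S,7R,9R,10R,11R)-9-hydroxy-1-oxolongipin-2-en-7-yl 3-methylbut-2-enoate, via C7 hemiacetal 23 (not isolated)
Conditions: 22 (5 equiv), SmI2 (0.3 equiv, pre-mixed with 22), THF, −10 °C
Reagents that add atoms: none
Why: In the Evans–Tishchenko reduction the samarium-bound hemiacetal of the C7 hydroxyl delivers its hydride to C9 from the face of the C7–O bond, which gives the 1,3-anti (9R) alcohol, turns the aldehyde into the C7 senecioate and leaves the C1 enone untouched.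

Step 14
Reactants: 24 (4R,5S,7R,9R,10R,11R)-9-hydroxy-1-oxolongipin-2-en-7-yl 3-methylbut-2-enoate; 25 3-methylbutanoyl chloride
Product: 26 (4R,5S,7R,9R,10R,11R)-9-(3-methylbutanoyloxy)-1-oxolongipin-2-en-7-yl 3-methylbut-2-enoate (CNP0214473.1)
Conditions: pyridine, DMAP, CH2Cl2, 40 °C
Reagents that add atoms: none
Why: DMAP-catalysed acylation esterifies the only free hydroxyl (C9) without touching any stereocentre.

Compound list
1 | methyl 3,3-dimethylpent-4-enoate | COC(=O)CC(C)(C)C=C | starting material
2 | 3,3-dimethylpent-4-enal | O=CCC(C)(C)C=C | intermediate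
3 | pent-1-en-3-one | CCC(=O)C=C | starting material
4 | (2S)-2-(2-methylbut-3-en-2-yl)-5-oxoheptanal | CCC(=O)CC[C@H](C=O)C(C)(C)C=C | intermediate
5 | (4R)-2-methyl-4-(2-methylbut-3-en-2-yl)cyclohex-2-en-1-one | O=C1C(C)=C[C@H](C(C)(C)C=C)CC1 | intermediate
6 | (1R,4R)-2-methyl-4-(2-methylbut-3-en-2-yl)cyclohex-2-en-1-ol, 1,4-trans | O[C@H]1C(C)=C[C@H](C(C)(C)C=C)CC1 | intermediate
7 | propanoic acid | CCC(=O)O | starting material
8 | (1S,4R)-2-methyl-4-(2-methylbut-3-en-2-yl)cyclohex-2-en-1-yl propanoate, 1,4-cis | CCC(=O)O[C@@H]1C(C)=C[C@H](C(C)(C)C=C)CC1 | intermediate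
9 | trimethylsilyl ketene acetal of 8 (not isolated) | CC=C(O[Si](C)(C)C)O[C@@H]1C(C)=C[C@H](C(C)(C)C=C)CC1 | intermediate
10 | trimethylsilyl ester of 11 (not isolated) | C[Si](C)(C)OC(=O)C(C)[C@H]1C(C)=CCC[C@H]1C(C)(C)C=C | intermediate
11 | 2-[(1S,6R)-2-methyl-6-(2-methylbut-3-en-2-yl)cyclohex-2-en-1-yl]propanoic acid, C4/C5 cis, C10 epimers | OC(=O)C(C)[C@H]1C(C)=CCC[C@H]1C(C)(C)C=C | intermediate
12 | acyl imidazolide of 11 (not isolated) | O=C(n1ccnc1)C(C)[C@H]1C(C)=CCC[C@H]1C(C)(C)C=C | intermediate
13 | N-methoxy-N-methyl amide of 11 | CON(C)C(=O)C(C)[C@H]1C(C)=CCC[C@H]1C(C)(C)C=C | intermediate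
14 | vinylmagnesium bromide | C=C[Mg]Br | starting material
15 | 4-[(1S,6R)-2-methyl-6-(2-methylbut-3-en-2-yl)cyclohex-2-en-1-yl]pent-1-en-3-one | C=CC(=O)C(C)[C@H]1C(C)=CCC[C@H]1C(C)(C)C=C | intermediate
16 | (4S,5R)-3,6,6,10-tetramethylbicyclo[5.4.0]undeca-2,7-dien-9-one, cis-fused | CC1C(=O)C=CC(C)(C)[C@@H]2CCC=C(C)[C@H]12 | intermediate
17 | (4S,5R)-3,6,6,10-tetramethylbicyclo[5.4.0]undeca-2,7-diene-1,9-dione, cis-fused | CC1C(=O)C=CC(C)(C)[C@@H]2CC(=O)C=C(C)[C@H]12 | intermediate
18 | dilithium bis-enolate of 17 (not isolated) | CC1=C([O-])C=CC(C)(C)[C@@H]2C=C([O-])C=C(C)[C@H]12.[Li+].[Li+] | intermediate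
19 | (4R,5S,10R,11R)-longipina-2,7-diene-1,9-dione | C1=CC(=O)[C@@]2(C)[C@@H]3C(=O)C=C(C)[C@H]2[C@@H]3C1(C)C | intermediate
20 | C7 pinacol boronate of longipin-2-ene-1,9-dione (not isolated) | CC1(C)OB(OC1(C)C)[C@@H]2CC(=O)[C@@]3(C)[C@@H]4C(=O)C=C(C)[C@H]3[C@@H]4C2(C)C | intermediate
21 | (4R,5S,7R,10R,11R)-7-hydroxylongipin-2-ene-1,9-dione | O[C@@H]1CC(=O)[C@@]2(C)[C@@H]3C(=O)C=C(C)[C@H]2[C@@H]3C1(C)C | intermediate
22 | 3-methylbut-2-enal | CC(C)=CC=O | starting material
23 | C7 hemiacetal of 21 and 22 (not isolated) | CC(C)=CC(O)O[C@@H]1CC(=O)[C@@]2(C)[C@@H]3C(=O)C=C(C)[C@H]2[C@@H]3C1(C)C | intermediate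
24 | (4R,5S,7R,9R,10R,11R)-9-hydroxy-1-oxolongipin-2-en-7-yl 3-methylbut-2-enoate | CC(C)=CC(=O)O[C@@H]1C[C@@H](O)[C@@]2(C)[C@@H]3C(=O)C=C(C)[C@H]2[C@@H]3C1(C)C | intermediate
25 | 3-methylbutanoyl chloride | CC(C)CC(=O)Cl | starting material
26 | CNP0214473.1 | CC(C)=CC(=O)O[C@@H]1C[C@@H](OC(=O)CC(C)C)[C@@]2(C)[C@@H]3C(=O)C=C(C)[C@H]2[C@@H]3C1(C)C | target

Total step count: 14. Longest linear sequence: 14 steps (1 to 26).

Steps most likely to fail

Step 11. The bis-enolate may be oxidised along other paths faster than the strained four-membered ring closes. These paths are intermolecular coupling and loss of two hydrogens from ring B followed by aromatisation. The fallback sets out from 17 and replaces electron transfer by a two-electron alkylation. Kinetic mono-enolisation at C11 (LDA, 1.05 equiv, then TMSCl) would give the cross-conjugated silyl dienol ether F1. NBS would brominate C11 from the face opposite to the axial C10 to give the 11-bromo enone F2. KHMDS would then form the C10 enolate, which displaces bromide with inversion. This is an intramolecular enolate alkylation, the classical entry to bicyclo[3.1.1]heptanes. The fallback comes back to the route at 19.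

Step 9. Initiation at the neopentyl vinyl group is slow and the vinyl ketone is electron-poor, so oligomerisation or catalyst decay may outrun closure of ring D. The fallback sets out from 13 and closes ring D by carbonyl condensation. MeMgBr would give the methyl ketone F3. CrO3/3,5-dimethylpyrazole would oxidise C1 to the ring B enone F4, which leaves the terminal vinyl group as the only electron-rich alkene. Ozonolysis (O3, then Me2S) would give the neopentyl, non-enolisable keto aldehyde F5. Base (KOH, MeOH) would then condense the methyl ketone carbon C8 with the C7 aldehyde. Under these equilibrating conditions C4 can also settle in its axial, cis-fused arrangement. The fallback comes back to the route at 17.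

Step 13. Hemiacetal formation at the neopentyl C7 hydroxyl and hydride transfer from an enal-derived hemiacetal may be slow. Retro-aldol opening of ring D or reductive coupling of the enal could then compete. The fallback sets out from 21 and separates the hydride delivery from the choice of ester. An Evans–Tishchenko reduction with 4-nitrobenzaldehyde would give the 7-(4-nitrobenzoate) 9-alcohol F6. Acylation with 25 would give the mixed diester F7. K2CO3 in MeOH would cleave the activated aromatic ester selectively to the 7-alcohol 9-isovalerate F8. 3-Methylbut-2-enoyl chloride with DMAP would then esterify C7. The fallback comes back to the route at 26.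

Further compounds
F1 | step 11 | C1 trimethylsilyl dienol ether of 17 (C11=C1) | CC1C(=O)C=CC(C)(C)[C@@H]2C=C(O[Si](C)(C)C)C=C(C)[C@H]12
F2 | step 11 | 11-bromo derivative of 17, bromine trans to C10 | CC1C(=O)C=CC(C)(C)[C@@H]2[C@@H](Br)C(=O)C=C(C)[C@H]12
F3 | step 9 | 3-[(1S,6R)-2-methyl-6-(2-methylbut-3-en-2-yl)cyclohex-2-en-1-yl]butan-2-one | CC(=O)C(C)[C@H]1C(C)=CCC[C@H]1C(C)(C)C=C
F4 | step 9 | 3-methyl-5-(2-methylbut-3-en-2-yl)-4-(3-oxobutan-2-yl)cyclohex-2-en-1-one, 4,5-cis | CC(=O)C(C)[C@H]1C(C)=CC(=O)C[C@H]1C(C)(C)C=C
F5 | step 9 | 2-methyl-2-[3-methyl-5-oxo-2-(3-oxobutan-2-yl)cyclohex-3-en-1-yl]propanal, cis | CC(=O)C(C)[C@H]1C(C)=CC(=O)C[C@H]1C(C)(C)C=O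
F6 | step 13 | 9-hydroxy-1-oxolongipin-2-en-7-yl 4-nitrobenzoate (7R,9R) | O=C(O[C@@H]1C[C@@H](O)[C@@]2(C)[C@@H]3C(=O)C=C(C)[C@H]2[C@@H]3C1(C)C)c1ccc(cc1)[N+](=O)[O-]
F7 | step 13 | 9-(3-methylbutanoyloxy)-1-oxolongipin-2-en-7-yl 4-nitrobenzoate (7R,9R) | O=C(O[C@@H]1C[C@@H](OC(=O)CC(C)C)[C@@]2(C)[C@@H]3C(=O)C=C(C)[C@H]2[C@@H]3C1(C)C)c1ccc(cc1)[N+](=O)[O-]
F8 | step 13 | 7-hydroxy-1-oxolongipin-2-en-9-yl 3-methylbutanoate (7R,9R) | O[C@@H]1C[C@@H](OC(=O)CC(C)C)[C@@]2(C)[C@@H]3C(=O)C=C(C)[C@H]2[C@@H]3C1(C)C
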